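# Proposed synthesis of CNP0289934.1 (9-O-feruloyl-5-methoxylariciresinol) by anodic quinone methide cycloetherification

## The problem

The target is the ferulate ester of a 7,9'-epoxylignan. Its core is an oxolane (ring A: O1, C2, C3, C4, C5) with a 4-hydroxy-3,5-dimethoxyphenyl (syringyl) group on C2, an acyloxymethyl arm on C3 and a 4-hydroxy-3-methoxybenzyl (guaiacylmethyl) group on C4. The configuration is (2S,3R,4R), that is 2,3-trans and 3,4-cis.

The carbon chain is that of a 2,3-dibenzylbutane-1,4-diol in which one benzylic carbon is bonded to one of the two terminal oxygens. A synthesis must therefore tell two nearly identical halves apart: syringyl from guaiacyl, and the hydroxymethyl group that enters the ring from the one that is esterified.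

C3 and C4 sit on the open chain and must be set absolutely. C2 is benzylic, α to oxygen and para to a phenol, so it is epimerisable. Its preferred configuration (aryl anti to both ring neighbours) can be dictated by C3 and C4.

Three groups limit the chemistry that can be used late:
- three free phenols;
- the cinnamate ester, whose alkene rules out late hydrogenation and whose acyl group rules out hydride, hydroxide and alkoxide;
- the O1–C2 benzylic ether, which ionises under acid and then epimerises or is attacked by the guaiacyl ring to give an aryltetralin.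

The enabling feature is that C2 is para to the free hydroxyl of a 2,6-dimethoxyphenol. Two-electron oxidation of that phenol turns C2 into the electrophilic carbon of a p-quinone methide, and the oxygen on C5 is placed to close a five-membered ring onto it. The two methoxy groups block the ortho positions against radical coupling.

## Retrosynthesis

**Ester and silyl groups (22 ⇒ 21 ⇒ 17 + 20).** The two aryl O–Si bonds of 21 and the acyl C–O bond of the ferulate are cut first. The ester is the most fragile bond and the cinnamate alkene the only group that forbids hydrogenation, so it is introduced last. This removes ten carbons and leaves alcohol 17 and the silylated acid 20 (from ferulic acid 18). The forward esterification must take the primary alcohol of 17 and ignore its free syringyl phenol. A Mitsunobu reaction does this because it activates the alcohol, not the acid, and only the carboxylic acid is acidic enough to serve as pronucleophile. Both silyl ethers must then fall to buffered fluoride without touching the ester.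

**Ring A (17 ⇒ 16 ⇒ 15).** The O1–C2 bond is cut. The neighbouring cuts compare as follows:
- Cutting O1–C5 would require C2 to be made first as a configurationally defined benzylic carbinol.
- Cutting C2–C3 or C3–C4 forms a C–C bond but asks the ring-forming step to control two or three stereocentres at once.
- Cutting O1–C2 leads to the acyclic diol 15, which has only two stereocentres, no functional group at C2, and a skeleton that is symmetric apart from the aryl substitution.

The forward step must oxidise one benzylic CH2 out of two, choose one hydroxyl out of two, and set C2. The first is secured by leaving only the syringyl phenol free, the second by ring size (oxolane against oxetane), and the third by the resident centres.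

**Diol (15 ⇒ 14 ⇒ 13).** The syringyl phenol is masked as a benzyl ether, removed by hydrogenolysis just before the oxidation. The two hydroxymethyl groups are traced to a γ-lactone. Tying the two chain ends into a ring lets the relative configuration of the two centres be set as a 3,4-trans relationship on a five-membered ring. Hydride reduction is asked only to open the lactone and spare an aryl silyl ether.

**Second benzyl group (13 ⇒ 8 + 12).** The bond from the lactone α-carbon to the guaiacylmethyl carbon is cut. Against cutting the central C–C bond (an unsymmetrical enolate coupling), this alkylation is convergent and brings the second aryl group in with its own protecting group. It sets the new centre trans to the existing β-substituent. Bromide 12 must carry a phenol protecting group that survives a lithium amide, LiAlH4 and hydrogenolysis, and leaves at the end without acid or hydrogen. A triisopropylsilyl ether is chosen.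

**First stereocentre (8 ⇒ 7 ⇒ 6 ⇒ 5 ⇒ 2 + 3).** The lactone C–O bond is cut to hydroxy acid 7, which comes from the half-ester 6 by reduction of the ester in the presence of the carboxylate. The stereocentre of 6 is traced to the alkene of the Stobbe half-ester 5, made from aldehyde 2 and dimethyl succinate 3. The Stobbe condensation delivers the two carboxyl groups already differentiated. An asymmetric hydrogenation must then set the one centre from which all others follow. Aldehyde 2 is the benzyl ether of syringaldehyde 1.

**Electrophile (12 ⇒ 11 ⇒ 10 ⇒ 9).** The C–Br bond, the benzylic C–H and the O–Si bond are cut in turn, leading to vanillin 9. The bromination must be neutral, because the silyloxybenzyl position ionises easily.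

## Roads not taken

**Alternative 1:** Ring A is taken from a preformed γ-aryl butenolide A1, and two C–C bonds are cut from it: C3–vinyl and C4=CH(aryl).
- Forward step: (CH2=CH)2CuLi adds to A1 anti to the aryl group, and the lactone enolate is condensed with silylated vanillin A2 and dehydrated to the (E)-benzylidene lactone A3.
- Merits: two C–C bonds form in one operation, all carbons of the lignan core are then in place, and 2,3-trans is fixed early by a reliable anti addition. In that respect it is more secure than the chosen plan, which sets C2 last.
- Weak points: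
  - The stereocentre of A1 is benzylic, allylic and α to the ring oxygen, so it is easily lost by γ-deprotonation.
  - C4 is still to be set, by hydrogenation of the benzylidene group from the face anti to C3, while the vinyl group must be kept or converted first.
  - The lactone carbonyl must be taken down to the C5 methylene by half-reduction and a Lewis acid/silane step, at a ring whose O1–C2 bond ionises readily.
  - The vinyl group must be cleaved to the hydroxymethyl arm beside electron-rich arenes.
- Comparison: the chosen plan sets against this a key-step product that needs no further change of oxidation level in the ring, and C3 and C4 fixed by hydrogenation and trans alkylation before the ring exists.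

**Alternative 2:** Ring A is cut across C2–C3 and C4–C5.
- Forward step: a carbonyl ylide generated from aldehyde 2 (O-silylmethylation, then fluoride) adds to the enoate alkene of the menthyloxyfuranone A4 to give the cis-fused bicycle A5 with the aryl group exo.
- Merits: ring A and all three stereocentres arise in one step. The cis fusion guarantees 3,4-cis, the auxiliary controls the face, and exo aryl gives 2,3-trans. In stereochemical economy this step is better than the chosen key step, which forms one bond and one centre.
- Weak points:
  - A non-stabilised aryl carbonyl ylide is hard to generate cleanly.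
  - The regiochemistry (aryl-bearing carbon to the α-carbon) and the exo preference are not assured.
  - The chiral auxiliary is stoichiometric.
  - After the cycloaddition, the acetal carbon on C4 is at the aldehyde level and must be turned into the guaiacylmethyl group by aryl addition and deoxygenation. The intermediate aldehyde is cis to the C3 substituent and α-epimerisable.
- Comparison: the chosen plan sets against this commodity starting materials and a key-step product that is two steps from the target.

**Alternative 3:** The cuts are C3–C4 and the bond from the C4 methylene to the guaiacyl ring.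
- Forward step: a low-valent nickel catalyst (NiBr2·glyme with a terpyridine-type ligand, reduced in situ) abstracts iodine from the β-iodo allyl ether A6. The C3 radical closes 5-exo onto the allyl group and the exocyclic radical is arylated by the arylzinc bromide A7 to give the tris-silyl ether A8.
- Merits: this is the most convergent road. One step forms the ring and two C–C bonds, the guaiacyl unit enters as a simple nucleophile, and the longest line is probably two or three steps shorter than in the chosen plan.
- Weak points:
  - The C3 radical is planar, so all three relative configurations depend on one chair-like transition state. The expected sense (2,3-trans, 3,4-cis) matches the target, but such cyclisations are usually only moderately selective.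
  - A6 must be made enantiopure at its benzylic ether carbon.
  - The primary silyl ether of A8 must be removed in the presence of two aryl silyl ethers before esterification.
- Comparison: the chosen plan concedes step count. It sets against this C3 and C4 fixed by a catalyst-controlled hydrogenation and a substrate-controlled trans alkylation, with only the thermodynamically biased C2 left to the ring-forming step.

Key step: step 11

Assumption: the (S,S) hand of Et-DuPhos is taken to deliver the (R)-acid 6; if the sense proves opposite, the (R,R) ligand is used and nothing else changes.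

## Route

Step 1
Reactants: 1 syringaldehyde
Product: 2 4-benzyloxy-3,5-dimethoxybenzaldehyde
Conditions: BnBr, K2CO3, DMF, 60 °C
Reagents that add atoms: benzyl bromide, BrCc1ccccc1
Why: Williamson O-benzylation of an acidic phenol; the benzyl ether withstands alkoxide, hydride and amide bases and is removed by hydrogenolysis just before the key step.

Step 2
Reactants: 2 4-benzyloxy-3,5-dimethoxybenzaldehyde; 3 dimethyl succinate
Product: 5 (E)-4-(4-benzyloxy-3,5-dimethoxyphenyl)-3-(methoxycarbonyl)but-3-enoic acid, via paraconic ester lactone 4 (not isolated)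
Conditions: NaOMe, MeOH, reflux; then aq. HCl
Reagents that add atoms: none
Why: Stobbe condensation: aldol addition of the succinate enolate, lactonisation to 4 and E1cB ring opening should give the (E)-alkylidene half-ester, with the two carboxyl groups already differentiated as ester and acid.

Step 3
Reactants: 5 (E)-4-(4-benzyloxy-3,5-dimethoxyphenyl)-3-(methoxycarbonyl)but-3-enoic acid
Product: 6 (R)-4-(4-benzyloxy-3,5-dimethoxyphenyl)-3-(methoxycarbonyl)butanoic acid
Conditions: [Rh(cod)((S,S)-Et-DuPhos)]BF4 (1 mol%), NaOMe (0.1 equiv), H2 (4 bar), MeOH, rt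
Reagents that add atoms: none
Why: Asymmetric hydrogenation of an itaconate-type half-ester, in which the carboxylate acts as second binding group; the catalyst sets the one stereocentre (the future C3 of ring A) from which the others derive, and the benzyl ether is inert to the homogeneous catalyst.

Step 4
Reactants: 6 (R)-4-(4-benzyloxy-3,5-dimethoxyphenyl)-3-(methoxycarbonyl)butanoic acid
Product: 8 (R)-4-(4-benzyloxy-3,5-dimethoxybenzyl)oxolan-2-one, via hydroxy acid 7 (not isolated)
Conditions: KOH (1 equiv), EtOH, 0 °C; CaCl2, NaBH4, EtOH, −10 °C to rt; then 2 M HCl, rt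
Reagents that add atoms: none
Why: Chemoselective borohydride reduction: the potassium carboxylate is inert to Ca(BH4)2 while the methyl ester is reduced, and acidification lactonises 7; the stereocentre is not involved.

Step 5
Reactants: 9 vanillin
Product: 10 3-methoxy-4-(triisopropylsilyloxy)benzaldehyde
Conditions: TIPSCl, imidazole, DMF, rt
Reagents that add atoms: triisopropylsilyl chloride, CC(C)[Si](Cl)(C(C)C)C(C)C
Why: Imidazole-promoted silylation of a phenol; the bulky aryl silyl ether is chosen to survive a lithium amide, LiAlH4 and hydrogenolysis and still fall to buffered fluoride at the end.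

Step 6
Reactants: 10 3-methoxy-4-(triisopropylsilyloxy)benzaldehyde
Product: 11 [3-methoxy-4-(triisopropylsilyloxy)phenyl]methanol
Conditions: NaBH4, MeOH/THF, 0 °C
Reagents that add atoms: none
Why: Borohydride reduction of an aromatic aldehyde; short exposure at 0 °C should leave the aryl silyl ether intact.

Step 7
Reactants: 11 [3-methoxy-4-(triisopropylsilyloxy)phenyl]methanol
Product: 12 4-(bromomethyl)-2-methoxy-1-(triisopropylsilyloxy)benzene
Conditions: CBr4, PPh3, CH2Cl2, 0 °C
Reagents that add atoms: carbon tetrabromide, BrC(Br)(Br)Br
Why: Appel bromination under neutral conditions, which avoids acid-promoted ionisation of the electron-rich benzylic position; the bromide is used at once.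

Step 8
Reactants: 8 (R)-4-(4-benzyloxy-3,5-dimethoxybenzyl)oxolan-2-one; 12 4-(bromomethyl)-2-methoxy-1-(triisopropylsilyloxy)benzene
Product: 13 (3R,4R)-4-(4-benzyloxy-3,5-dimethoxybenzyl)-3-[3-methoxy-4-(triisopropylsilyloxy)benzyl]oxolan-2-one
Conditions: LiHMDS, THF, −78 °C; then 12, DMPU, −78 to −30 °C
Reagents that add atoms: none
Why: Alkylation of the lithium enolate of a β-substituted γ-butyrolactone; the bromide approaches anti to the β-benzyl group, so the new centre (the future C4 of ring A) should be set trans to the existing one.

Step 9
Reactants: 13 (3R,4R)-4-(4-benzyloxy-3,5-dimethoxybenzyl)-3-[3-methoxy-4-(triisopropylsilyloxy)benzyl]oxolan-2-one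
Product: 14 (2R,3R)-2-(4-benzyloxy-3,5-dimethoxybenzyl)-3-[3-methoxy-4-(triisopropylsilyloxy)benzyl]butane-1,4-diol
Conditions: LiAlH4, THF, 0 °C; then H2O, aq. NaOH
Reagents that add atoms: none
Why: Hydride reduction of a lactone to the 1,4-diol; neither stereocentre is enolisable once the carbonyl is gone, and benzyl and triisopropylsilyl aryl ethers should tolerate the reagent at 0 °C.

Step 10
Reactants: 14 (2R,3R)-2-(4-benzyloxy-3,5-dimethoxybenzyl)-3-[3-methoxy-4-(triisopropylsilyloxy)benzyl]butane-1,4-diol
Product: 15 (2R,3R)-2-(4-hydroxy-3,5-dimethoxybenzyl)-3-[3-methoxy-4-(triisopropylsilyloxy)benzyl]butane-1,4-diol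
Conditions: H2 (1 atm), Pd/C, EtOAc, rt
Reagents that add atoms: none
Why: Hydrogenolysis of the aryl benzyl ether in a neutral aprotic solvent; the silyl ether and the diol are untouched, and the product carries the single free phenol that directs the key step.

Step 11
Reactants: 15 (2R,3R)-2-(4-hydroxy-3,5-dimethoxybenzyl)-3-[3-methoxy-4-(triisopropylsilyloxy)benzyl]butane-1,4-diol
Product: 17 [(2S,3R,4R)-2-(4-hydroxy-3,5-dimethoxyphenyl)-4-[3-methoxy-4-(triisopropylsilyloxy)benzyl]oxolan-3-yl]methanol, via p-quinone methide 16 (not isolated)
Conditions: graphite anode, Pt cathode, undivided cell, LiClO4 (0.1 M), 2,6-lutidine (3 equiv), MeCN/CH2Cl2 (4:1), 5 mM, controlled potential at the first anodic wave of 15, 2.0–2.2 F/mol, 0 °C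
Reagents that add atoms: none
Why: Loss of one electron and one proton from the free syringyl phenol (lutidine as proton acceptor) gives a phenoxyl radical at a potential well below that of the silylated guaiacyl ring, and loss of a second electron and the benzylic proton, directly or by radical disproportionation, gives p-quinone methide 16. The closest known reaction type is the oxidation of 4-alkyl-2,6-dimethoxyphenols, by DDQ, Ag2O or an anode, to p-quinone methides that are captured by a tethered hydroxyl, the event that also closes the oxolane rings in biomimetic syringaresinol-type dimerisations. Ring A closes by a 5-exo-trig oxa-1,6-addition of the hydroxyl on the guaiacylmethyl-bearing arm to the methide carbon, which forms O1–C2 and restores the phenol; the other hydroxyl could only give an oxetane and stays free. The new stereocentre C2 is controlled by C3 and C4: the aryl group should end anti to both ring substituents (2,3-trans), since this is the less strained mode of closure and, the addition being reversible through 16, also the epimer that accumulates on equilibration. Site selectivity rests on the free versus silylated phenol, and the two methoxy groups block ortho coupling of the phenoxyl radical. Working with base at the foot of the first wave keeps the phenoxonium ion, and with it ipso capture to spirodienones, out of play, and the non-acidic medium denies the guaiacyl ring a Friedel–Crafts attack on C2. Charge is limited to about 2 F/mol because 17 is itself an oxidisable phenol.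

Step 12
Reactants: 18 ferulic acid
Product: 20 (E)-3-[4-(tert-butyldimethylsilyloxy)-3-methoxyphenyl]prop-2-enoic acid, via bis-silylated ferulate 19 (not isolated)
Conditions: TBSCl, imidazole, DMF, rt; then AcOH/THF/H2O (3:1:1), rt
Reagents that add atoms: tert-butyldimethylsilyl chloride, CC(C)(C)[Si](C)(C)Cl
Why: Exhaustive silylation followed by selective hydrolysis of the labile silyl ester; the aryl silyl ether survives dilute acetic acid and the (E)-alkene is not touched.

Step 13
Reactants: 17 [(2S,3R,4R)-2-(4-hydroxy-3,5-dimethoxyphenyl)-4-[3-methoxy-4-(triisopropylsilyloxy)benzyl]oxolan-3-yl]methanol; 20 (E)-3-[4-(tert-butyldimethylsilyloxy)-3-methoxyphenyl]prop-2-enoic acid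
Product: 21 [(2S,3R,4R)-2-(4-hydroxy-3,5-dimethoxyphenyl)-4-[3-methoxy-4-(triisopropylsilyloxy)benzyl]oxolan-3-yl]methyl (E)-3-[4-(tert-butyldimethylsilyloxy)-3-methoxyphenyl]prop-2-enoate
Conditions: PPh3, DIAD, THF, 0 °C to rt
Reagents that add atoms: none
Why: Mitsunobu esterification: the primary alcohol is activated as its alkoxyphosphonium ion and displaced by the carboxylate, the only pronucleophile acidic enough to be engaged; no acyl donor is present, so the hindered free phenol is not acylated, and no stereocentre is involved.

Step 14
Reactants: 21 [(2S,3R,4R)-2-(4-hydroxy-3,5-dimethoxyphenyl)-4-[3-methoxy-4-(triisopropylsilyloxy)benzyl]oxolan-3-yl]methyl (E)-3-[4-(tert-butyldimethylsilyloxy)-3-methoxyphenyl]prop-2-enoate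
Product: 22 [(2S,3R,4R)-2-(4-hydroxy-3,5-dimethoxyphenyl)-4-(4-hydroxy-3-methoxybenzyl)oxolan-3-yl]methyl (E)-3-(4-hydroxy-3-methoxyphenyl)prop-2-enoate (CNP0289934.1)
Conditions: Bu4NF, AcOH, THF, 0 °C
Reagents that add atoms: none
Why: Fluoride cleavage of both aryl silyl ethers, which are far more labile than alkyl ones; acetic acid protonates the phenoxides as they form, so the cinnamate ester should not be cleaved and C2 should not epimerise through a quinone methide.

## Compound list

1 | syringaldehyde | COc1cc(C=O)cc(OC)c1O | starting material
2 | 4-benzyloxy-3,5-dimethoxybenzaldehyde | COc1cc(C=O)cc(OC)c1OCc1ccccc1 | intermediate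
3 | dimethyl succinate | COC(=O)CCC(=O)OC | starting material
4 | methyl 2-(4-benzyloxy-3,5-dimethoxyphenyl)-5-oxooxolane-3-carboxylate (paraconic ester, stereoisomer mixture) | COC(=O)C1CC(=O)OC1c1cc(OC)c(OCc2ccccc2)c(OC)c1 | intermediate (not isolated)
5 | (E)-4-(4-benzyloxy-3,5-dimethoxyphenyl)-3-(methoxycarbonyl)but-3-enoic acid | COC(=O)/C(=C/c1cc(OC)c(OCc2ccccc2)c(OC)c1)CC(=O)O | intermediate
6 | (R)-4-(4-benzyloxy-3,5-dimethoxyphenyl)-3-(methoxycarbonyl)butanoic acid | COC(=O)[C@H](Cc1cc(OC)c(OCc2ccccc2)c(OC)c1)CC(=O)O | intermediate
7 | (R)-4-(4-benzyloxy-3,5-dimethoxyphenyl)-3-(hydroxymethyl)butanoic acid | OC[C@H](Cc1cc(OC)c(OCc2ccccc2)c(OC)c1)CC(=O)O | intermediate (not isolated)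
8 | (R)-4-(4-benzyloxy-3,5-dimethoxybenzyl)oxolan-2-one | O=C1C[C@@H](Cc2cc(OC)c(OCc3ccccc3)c(OC)c2)CO1 | intermediate
9 | vanillin | COc1cc(C=O)ccc1O | starting material
10 | 3-methoxy-4-(triisopropylsilyloxy)benzaldehyde | COc1cc(C=O)ccc1O[Si](C(C)C)(C(C)C)C(C)C | intermediate
11 | [3-methoxy-4-(triisopropylsilyloxy)phenyl]methanol | COc1cc(CO)ccc1O[Si](C(C)C)(C(C)C)C(C)C | intermediate
12 | 4-(bromomethyl)-2-methoxy-1-(triisopropylsilyloxy)benzene | COc1cc(CBr)ccc1O[Si](C(C)C)(C(C)C)C(C)C | intermediate
13 | (3R,4R)-4-(4-benzyloxy-3,5-dimethoxybenzyl)-3-[3-methoxy-4-(triisopropylsilyloxy)benzyl]oxolan-2-one | O=C1[C@H](Cc2ccc(O[Si](C(C)C)(C(C)C)C(C)C)c(OC)c2)[C@@H](Cc2cc(OC)c(OCc3ccccc3)c(OC)c2)CO1 | intermediate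
14 | (2R,3R)-2-(4-benzyloxy-3,5-dimethoxybenzyl)-3-[3-methoxy-4-(triisopropylsilyloxy)benzyl]butane-1,4-diol | OC[C@H](Cc1cc(OC)c(OCc2ccccc2)c(OC)c1)[C@@H](Cc1ccc(O[Si](C(C)C)(C(C)C)C(C)C)c(OC)c1)CO | intermediate
15 | (2R,3R)-2-(4-hydroxy-3,5-dimethoxybenzyl)-3-[3-methoxy-4-(triisopropylsilyloxy)benzyl]butane-1,4-diol | OC[C@H](Cc1cc(OC)c(O)c(OC)c1)[C@@H](Cc1ccc(O[Si](C(C)C)(C(C)C)C(C)C)c(OC)c1)CO | intermediate
16 | 4-[(2R,3R)-4-hydroxy-2-(hydroxymethyl)-3-[3-methoxy-4-(triisopropylsilyloxy)benzyl]butylidene]-2,6-dimethoxycyclohexa-2,5-dien-1-one (p-quinone methide) | O=C1C(OC)=CC(=C[C@@H](CO)[C@@H](Cc2ccc(O[Si](C(C)C)(C(C)C)C(C)C)c(OC)c2)CO)C=C1OC | intermediate (not isolated)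
17 | [(2S,3R,4R)-2-(4-hydroxy-3,5-dimethoxyphenyl)-4-[3-methoxy-4-(triisopropylsilyloxy)benzyl]oxolan-3-yl]methanol | OC[C@H]1[C@@H](Cc2ccc(O[Si](C(C)C)(C(C)C)C(C)C)c(OC)c2)CO[C@@H]1c1cc(OC)c(O)c(OC)c1 | intermediate
18 | ferulic acid | COc1cc(/C=C/C(=O)O)ccc1O | starting material
19 | tert-butyldimethylsilyl (E)-3-[4-(tert-butyldimethylsilyloxy)-3-methoxyphenyl]prop-2-enoate | COc1cc(/C=C/C(=O)O[Si](C)(C)C(C)(C)C)ccc1O[Si](C)(C)C(C)(C)C | intermediate (not isolated)
20 | (E)-3-[4-(tert-butyldimethylsilyloxy)-3-methoxyphenyl]prop-2-enoic acid | COc1cc(/C=C/C(=O)O)ccc1O[Si](C)(C)C(C)(C)C | intermediate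
21 | [(2S,3R,4R)-2-(4-hydroxy-3,5-dimethoxyphenyl)-4-[3-methoxy-4-(triisopropylsilyloxy)benzyl]oxolan-3-yl]methyl (E)-3-[4-(tert-butyldimethylsilyloxy)-3-methoxyphenyl]prop-2-enoate | COc1cc(/C=C/C(=O)OC[C@H]2[C@@H](Cc3ccc(O[Si](C(C)C)(C(C)C)C(C)C)c(OC)c3)CO[C@@H]2c2cc(OC)c(O)c(OC)c2)ccc1O[Si](C)(C)C(C)(C)C | intermediate
22 | [(2S,3R,4R)-2-(4-hydroxy-3,5-dimethoxyphenyl)-4-(4-hydroxy-3-methoxybenzyl)oxolan-3-yl]methyl (E)-3-(4-hydroxy-3-methoxyphenyl)prop-2-enoate | COc1cc(/C=C/C(=O)OC[C@H]2[C@@H](Cc3ccc(O)c(OC)c3)CO[C@@H]2c2cc(OC)c(O)c(OC)c2)ccc1O | target

## Step count and least certain steps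

Total step count: 14. Longest linear sequence: 10 steps (steps 1, 2, 3, 4, 8, 9, 10, 11, 13 and 14, from syringaldehyde 1).

**Step 11 (key step).** Three processes are most likely to go wrong:
- over-oxidation of the cyclised phenol, which is about as easily oxidised as the precursor and has a weak α-alkoxy benzylic C–H;
- diversion of the oxidised phenol into ipso capture by a hydroxyl (spirocyclisation through the phenoxonium ion);
- passivation of the anode by phenolic films.

Fallback: set out from 15 and give up the electrode for a two-stage chemical sequence. Stoichiometric Ag2O in dry CH2Cl2 at 0 °C dehydrogenates the phenol to the discrete p-quinone methide 16 and does not oxidise the silylated ring. The silver is filtered off. Ring closure is then triggered separately by a catalytic amount of pyridinium p-toluenesulfonate at −20 °C, which also lets the C2 epimers equilibrate. Oxidation and ring closure are decoupled, so the product phenol is exposed to the oxidant as little as possible. The sequence returns to the route at 17 and makes no new compound.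

**Step 3.** The hydrogenation may give insufficient enantioselectivity, or the opposite sense of induction, with the bulky trioxygenated aryl group. Fallback: set out from 5, hydrogenate without a chiral ligand ([Rh(cod)(dppb)]BF4, H2, MeOH; the benzyl ether is spared) to the racemic half-ester F1. Resolve it by crystallising the salt of the (R)-acid with 1-phenylethylamine, the 1-phenylethylammonium salt F2; the hand of the amine is chosen by whichever gives the less soluble salt of the (R)-acid. Acidification returns to the route at 6.

**Step 8.** The electron-rich silyloxybenzyl bromide 12 may ionise and self-condense before it is alkylated, and proton exchange between product and enolate may lead to double alkylation. Fallback: set out from 8 and the stable aldehyde 10 and replace the alkylation by an aldol addition (LiHMDS, THF, −78 °C). This gives, again anti to the β-substituent, the aldol adduct (3S,4R)-4-(4-benzyloxy-3,5-dimethoxybenzyl)-3-[hydroxy(3-methoxy-4-triisopropylsilyloxyphenyl)methyl]oxolan-2-one F3 as a mixture of carbinol epimers. Hydrogenolysis (H2, Pd(OH)2/C, EtOAc–AcOH) removes the benzylic hydroxyl and the benzyl ether together to give the phenolic trans-lactone F4. LiAlH4 reduction of F4 returns to the route at 15.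

**Step 13.** The free syringyl phenol may be O-alkylated in competition with the carboxylate, and conversion at the β-branched primary alcohol may be slow. Fallback: set out from 17 and mask the phenol selectively as its allyl ether F5 (allyl bromide, K2CO3, acetone; only the phenol is acidic enough). Esterify the alcohol with 20 by acid activation (EDC·HCl, DMAP, CH2Cl2) to the allyl-protected ester F6. Remove the allyl group with Pd(PPh3)4 and morpholine in THF, which returns to the route at 21.

## Further compounds

F0 | step 11 | none | none
F1 | step 3 | racemic 4-(4-benzyloxy-3,5-dimethoxyphenyl)-3-(methoxycarbonyl)butanoic acid | COC(=O)C(Cc1cc(OC)c(OCc2ccccc2)c(OC)c1)CC(=O)O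
F2 | step 3 | 1-phenylethylammonium (R)-4-(4-benzyloxy-3,5-dimethoxyphenyl)-3-(methoxycarbonyl)butanoate (hand of the amine not encoded in the SMILES) | COC(=O)[C@H](Cc1cc(OC)c(OCc2ccccc2)c(OC)c1)CC(=O)[O-].CC([NH3+])c1ccccc1
F3 | step 8 | (3S,4R)-4-(4-benzyloxy-3,5-dimethoxybenzyl)-3-[hydroxy(3-methoxy-4-triisopropylsilyloxyphenyl)methyl]oxolan-2-one (carbinol epimers) | O=C1[C@H](C(O)c2ccc(O[Si](C(C)C)(C(C)C)C(C)C)c(OC)c2)[C@@H](Cc2cc(OC)c(OCc3ccccc3)c(OC)c2)CO1
F4 | step 8 | (3R,4R)-4-(4-hydroxy-3,5-dimethoxybenzyl)-3-[3-methoxy-4-(triisopropylsilyloxy)benzyl]oxolan-2-one | O=C1[C@H](Cc2ccc(O[Si](C(C)C)(C(C)C)C(C)C)c(OC)c2)[C@@H](Cc2cc(OC)c(O)c(OC)c2)CO1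
F5 | step 13 | [(2S,3R,4R)-2-(4-allyloxy-3,5-dimethoxyphenyl)-4-[3-methoxy-4-(triisopropylsilyloxy)benzyl]oxolan-3-yl]methanol | OC[C@H]1[C@@H](Cc2ccc(O[Si](C(C)C)(C(C)C)C(C)C)c(OC)c2)CO[C@@H]1c1cc(OC)c(OCC=C)c(OC)c1
F6 | step 13 | [(2S,3R,4R)-2-(4-allyloxy-3,5-dimethoxyphenyl)-4-[3-methoxy-4-(triisopropylsilyloxy)benzyl]oxolan-3-yl]methyl (E)-3-[4-(tert-butyldimethylsilyloxy)-3-methoxyphenyl]prop-2-enoate | COc1cc(/C=C/C(=O)OC[C@H]2[C@@H](Cc3ccc(O[Si](C(C)C)(C(C)C)C(C)C)c(OC)c3)CO[C@@H]2c2cc(OC)c(OCC=C)c(OC)c2)ccc1O[Si](C)(C)C(C)(C)C
A1 | alternative 1 | (S)-5-[4-(tert-butyldimethylsilyloxy)-3,5-dimethoxyphenyl]furan-2(5H)-one | O=C1C=C[C@@H](c2cc(OC)c(O[Si](C)(C)C(C)(C)C)c(OC)c2)O1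
A2 | alternative 1 | 4-(tert-butyldimethylsilyloxy)-3-methoxybenzaldehyde | COc1cc(C=O)ccc1O[Si](C)(C)C(C)(C)C
A3 | alternative 1 | (E)-α-[4-(tert-butyldimethylsilyloxy)-3-methoxybenzylidene]-β-vinyl-γ-[4-(tert-butyldimethylsilyloxy)-3,5-dimethoxyphenyl]-γ-butyrolactone, β and γ trans | C=C[C@H]2/C(=C\c3ccc(O[Si](C)(C)C(C)(C)C)c(OC)c3)C(=O)O[C@@H]2c2cc(OC)c(O[Si](C)(C)C(C)(C)C)c(OC)c2
A4 | alternative 2 | (5S)-5-[(1S,2R,5S)-menthyloxy]furan-2(5H)-one | O=C1C=C[C@@H](O[C@H]2C[C@@H](C)CC[C@@H]2C(C)C)O1
A5 | alternative 2 | cis-fused 6-(4-benzyloxy-3,5-dimethoxyphenyl)-4-menthyloxy-3,7-dioxabicyclo[3.3.0]octan-2-one, aryl exo | O=C1[C@H]2[C@@H]([C@@H](O[C@H]3C[C@@H](C)CC[C@@H]3C(C)C)O1)CO[C@@H]2c1cc(OC)c(OCc2ccccc2)c(OC)c1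
A6 | alternative 3 | (1R)-1-(allyloxy)-1-[4-(tert-butyldimethylsilyloxy)-3,5-dimethoxyphenyl]-3-(tert-butyldimethylsilyloxy)-2-iodopropane (iodide epimers) | C=CCO[C@H](c1cc(OC)c(O[Si](C)(C)C(C)(C)C)c(OC)c1)C(I)CO[Si](C)(C)C(C)(C)C
A7 | alternative 3 | [4-(tert-butyldimethylsilyloxy)-3-methoxyphenyl]zinc bromide | COc1cc([Zn]Br)ccc1O[Si](C)(C)C(C)(C)C
A8 | alternative 3 | 5-methoxylariciresinol tris(tert-butyldimethylsilyl) ether | CC(C)(C)[Si](C)(C)OC[C@H]2[C@@H](Cc3ccc(O[Si](C)(C)C(C)(C)C)c(OC)c3)CO[C@@H]2c2cc(OC)c(O[Si](C)(C)C(C)(C)C)c(OC)c2
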